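## The problem

Compound 12 is a depside. Ring A (a 2,4-dimethoxy-6-pentylbenzoyl unit) and ring B (a 2-hydroxy-6-pentylbenzoic acid) are joined only by an aryl ester from the ring A carboxyl to the C4 oxygen of ring B. There is no stereocentre and no ring to close, so the task is regiochemistry on two nearly identical arenes and keeping their oxygen functions apart. Ring A carries two methyl ethers while ring B keeps a free C2 hydroxyl and a free C1 carboxyl. This rules out O-methylation after the rings are joined and any late deprotection with strong Lewis acids. The depside link is an activated aryl ester that nucleophilic bases and alkoxides can cleave or transfer, although its carbonyl is screened by the ortho methoxy and ortho pentyl groups. The ring B acid is a salicylic acid of the resorcylic type and loses CO2 on heating or in strong acid, so it should appear last and under mild conditions. Both rings keep open positions that electrophilic chlorine would attack, so any oxidant that releases it needs a scavenger. The enabling feature is that the carboxyl carbon on C1 of ring B lies ortho to the free C2 hydroxyl, para to the C4 ester oxygen and beside the C6 pentyl chain. Without that carbon, ring B is olivetol acylated once by the ring A acid, and the hydroxyl can direct a one-carbon electrophile back to C1.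

## Retrosynthesis

**12 to 11.** The last bond cut is the C–OH bond of the carboxyl group, which traces acid 12 to salicylaldehyde 11. Direct carboxylation of the phenol with magnesium methyl carbonate (MeOMgOCO2Me) needs hot dipolar solvent, which endangers both the depside ester and the acid being formed. The aldehyde is neutral, cannot decarboxylate and is oxidised by chlorite at room temperature in a weakly acidic buffer. The forward step must oxidise without halogenating either ring.

**11 to 8 and 9.** The bond from C1 of ring B to the formyl carbon is cut, giving olivetol monoester 8 and formaldehyde 9. Cutting the ester first would need a ring B acid protected as an ester and a later deprotection. Here the precursor is a monoester of a symmetrical diol with no protecting group. The forward reaction has to choose the ortho carbon beside the pentyl chain over the ortho carbon between the two oxygens, and must leave the ester alone.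

**8 to 7 and 1.** The acyl C–O bond of the depside is cut, giving acid chloride 7 and olivetol 1. Because 1 is symmetrical, the only selectivity asked is one acylation instead of two, which an excess of the diol provides.

**7 to 6 to 5.** Two functional group changes lead from the acid chloride through acid 6 to aldehyde 5. The aldehyde is chosen because it is the product of the most regioselective way to put one carbon on ring A.

**5 to 2 and 3.** The bond from C1 of ring A to the formyl carbon is cut, giving 1,3-dimethoxy-5-pentylbenzene 2 and N,N-dimethylformamide 3. An electrophilic formylation is required here. Directed lithiation of 2 would go to the carbon between the two methoxy groups and give the wrong isomer.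

**2 to 1.** The two O–CH3 bonds are cut, returning to olivetol 1, so one commercial arene supplies both rings.

## Roads not taken

**Alternative 1:** Ring B is cut across two ring bonds to a cyclohexanedione, A1 (benzyl 2-hydroxy-4-oxo-6-pentylcyclohex-2-ene-1-carboxylate, racemic, trans). In the forward direction dibenzyl malonate A2 adds to (E)-non-3-en-2-one A3 in a Michael reaction. The methyl ketone enolate then closes the ring by Claisen condensation onto one malonate ester. O-acylation of A1 with acid chloride 7, dehydrogenation to the benzyl ester A4 and hydrogenolysis would give 12.
- Merit: the carboxyl carbon comes from the malonate, so its position on ring B is fixed by construction. This is better than the chosen plan, whose site selectivity is untested. It also needs no olivetol for ring B and is more convergent.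
- Weak points: A1 has two enol oxygens and a nucleophilic carbon between them, so acylation can go to the wrong oxygen or to carbon. The aromatisation then needs an oxidant in the presence of an enol ester and the electron-rich ring A. Two stereocentres are made only to be destroyed, and a benzyl ester must be carried and removed.
- Comparison: the step count is about the same. The chosen plan offers no protecting group, only two operations after the rings are joined, and a known fallback that repairs the regiochemistry.

**Alternative 2:** Ring A is cut across two ring bonds and built on the ester by cycloaddition, the key step giving A5 (benzyl 2-(benzyloxy)-4-[(2,4-dimethoxy-6-pentylbenzoyl)oxy]-6-pentylbenzoate). The Brassard diene A6 would add across the triple bond of ynoate A7, which is the oct-2-ynoyl ester of the protected ring B phenol A8. Loss of the silyloxy group as silanol aromatises the adduct, and double hydrogenolysis of A5 ends the route.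
- Merit: the diene polarity fixes the ring A substitution pattern with no isomer question, and the end game is a neutral hydrogenolysis with no oxidant near electron-rich rings. In both respects it is better than the chosen plan.
- Weak points: a β-alkyl ynoate is a sluggish dienophile, and the heating it needs strains an aryl ynoate. Conjugate addition of the ketene acetal can compete with cycloaddition. Loss of the methoxy group instead of the silyloxy group would leave a free hydroxyl on ring A. A8 needs a multistep, selectively protected synthesis of its own, and A6 is moisture sensitive.
- Comparison: the chosen plan is several steps shorter, uses only bench-stable reagents and needs no benzyl groups.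

**Alternative 3:** The depside C–O bond and one ring A bond are cut together, the key step giving A9 (benzyl 2-(benzyloxy)-4-[(2,4-dihydroxy-6-pentylbenzoyl)oxy]-6-pentylbenzoate). Heating the diketo-dioxinone A10 with phenol A8 would release an acylketene, which the phenol captures. The resulting aryl trioxododecanoate closes ring A by aldol condensation and dehydration. Methylation of both ring A hydroxyls would then give A5, and hydrogenolysis 12.
- Merit: it is the most convergent construction, making the depside bond and ring A in one neutral thermal operation with unambiguous ring A regiochemistry. It avoids the hindered acid chloride coupling, an advantage over the chosen plan.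
- Weak points: ring A arrives with free hydroxyls, so a methylation next to an aryl ester must be added. The triketo aryl ester can instead lactonise to a pyranone and expel A8, which destroys the depside link. A8 and A10 each need several steps.
- Comparison: the chosen plan brings ring A already methylated, carries no protecting group on ring B and is shorter overall.

Key step: step 6

Assumption: paraformaldehyde is entered as monomeric formaldehyde 9, and the counter-ion of iminium salt 4 is drawn as chloride although dichlorophosphate is also present.

## Route

Step 1
Reactants: 1 olivetol (5-pentylbenzene-1,3-diol)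
Product: 2 1,3-dimethoxy-5-pentylbenzene
Conditions: MeI, K2CO3, DMF, rt
Reagents that add atoms: iodomethane, CI
Why: Williamson ether synthesis on both phenols; K2CO3 in a dipolar aprotic solvent gives O-methylation of resorcinols with little C-methylation.

Step 2
Reactants: 2 1,3-dimethoxy-5-pentylbenzene; 3 N,N-dimethylformamide
Product: 5 2,4-dimethoxy-6-pentylbenzaldehyde, via aryl iminium chloride 4 (not isolated)
Conditions: POCl3, DMF, 0 °C to 60 °C; then aq NaOAc
Reagents that add atoms: water, O
Why: Vilsmeier–Haack formylation; the chloroiminium ion attacks the carbon that is para to one methoxy group and beside the pentyl chain in preference to the more crowded carbon between the two methoxy groups, as is usual for 5-alkylresorcinol dimethyl ethers. Hydrolysis of iminium salt 4 on work-up releases the aldehyde.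

Step 3
Reactants: 5 2,4-dimethoxy-6-pentylbenzaldehyde
Product: 6 2,4-dimethoxy-6-pentylbenzoic acid
Conditions: NaClO2, NaH2PO4, 2-methylbut-2-ene, t-BuOH/H2O, rt
Reagents that add atoms: sodium chlorite, [Na+].[O-]Cl=O
Why: Pinnick oxidation; chlorous acid adds to the aldehyde and fragments to the acid and HOCl, which the alkene removes before it can chlorinate the electron-rich ring.

Step 4
Reactants: 6 2,4-dimethoxy-6-pentylbenzoic acid
Product: 7 2,4-dimethoxy-6-pentylbenzoyl chloride
Conditions: (COCl)2, DMF (cat.), CH2Cl2, 0 °C to rt; evaporated and used crude
Reagents that add atoms: oxalyl chloride, O=C(Cl)C(=O)Cl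
Why: Acid chloride formation through the catalytic Vilsmeier chloride; the conditions are neutral to weakly acidic and do not touch the methyl ethers.

Step 5
Reactants: 7 2,4-dimethoxy-6-pentylbenzoyl chloride; 1 olivetol
Product: 8 3-hydroxy-5-pentylphenyl 2,4-dimethoxy-6-pentylbenzoate
Conditions: 1 (3 equiv), Et3N, DMAP (cat.), CH2Cl2, 0 °C to rt, slow addition of 7
Reagents that add atoms: none
Why: DMAP-catalysed O-acylation of a phenol by an acid chloride; the excess of the symmetrical diol and the slow addition should hold the reaction at the monoester. The first aroyl group also makes the remaining phenol less nucleophilic, and unreacted olivetol is recovered.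

Step 6
Reactants: 8 3-hydroxy-5-pentylphenyl 2,4-dimethoxy-6-pentylbenzoate; 9 formaldehyde (as paraformaldehyde)
Product: 11 4-formyl-3-hydroxy-5-pentylphenyl 2,4-dimethoxy-6-pentylbenzoate, via magnesium salt of salicyl alcohol 10 (not isolated)
Conditions: MgCl2 (anhydrous), Et3N, (CH2O)n, THF, reflux; then 1 M HCl
Reagents that add atoms: none
Why: MgCl2 and Et3N turn phenol 8 into its chloromagnesium phenoxide, which binds monomeric formaldehyde and passes it to an ortho carbon through a six-membered chelated transition state, and rearomatisation gives the magnesium salt of salicyl alcohol 10. A second formaldehyde then takes hydride from the benzylic alkoxide inside the magnesium chelate, an Oppenauer-type transfer, so that aldehyde 11 and methanol result. The closest known reaction type is the Casnati–Skattebøl ortho-formylation of magnesium phenoxides, which is established for 3,5-disubstituted phenols and for phenols that carry ester groups. No ring is closed and no stereocentre is formed. The step needs site selectivity between the two carbons ortho to the hydroxyl and chemoselectivity against the depside ester. The carbon beside the pentyl chain is para to the ester oxygen and so receives its lone-pair donation, whereas the carbon between the two oxygens feels the inductive pull of the acyloxy group at close range and is shielded by the twisted 2,6-disubstituted benzoate; chelation confines attack to the ortho carbons, so the carbon para to the hydroxyl stays untouched. The ester should survive because Et3N is not nucleophilic and the ester carbonyl is screened on both sides by the methoxy and pentyl groups of ring A. The product is held as a deactivated magnesium chelate, which should prevent a second formylation.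

Step 7
Reactants: 11 4-formyl-3-hydroxy-5-pentylphenyl 2,4-dimethoxy-6-pentylbenzoate
Product: 12 4-[(2,4-dimethoxy-6-pentylbenzoyl)oxy]-2-hydroxy-6-pentylbenzoic acid
Conditions: NaClO2, NaH2PO4, 2-methylbut-2-ene (large excess), t-BuOH/THF/H2O, 0 °C to rt
Reagents that add atoms: sodium chlorite, [Na+].[O-]Cl=O
Why: Pinnick oxidation, a method first developed on hydroxybenzaldehydes; the phosphate buffer is too weakly acidic to hydrolyse the depside ester, and the low temperature avoids decarboxylation of the salicylic acid. The excess alkene removes HOCl before it can chlorinate either ring.

## Compound list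

1 | olivetol (5-pentylbenzene-1,3-diol) | CCCCCc1cc(O)cc(O)c1 | starting material
2 | 1,3-dimethoxy-5-pentylbenzene | CCCCCc1cc(OC)cc(OC)c1 | intermediate
3 | N,N-dimethylformamide | CN(C)C=O | starting material
4 | [(2,4-dimethoxy-6-pentylphenyl)methylidene]dimethylazanium chloride (aryl iminium chloride, formed in the flask in step 2) | CCCCCc1cc(OC)cc(OC)c1C=[N+](C)C.[Cl-] | intermediate
5 | 2,4-dimethoxy-6-pentylbenzaldehyde | CCCCCc1cc(OC)cc(OC)c1C=O | intermediate
6 | 2,4-dimethoxy-6-pentylbenzoic acid | CCCCCc1cc(OC)cc(OC)c1C(=O)O | intermediate
7 | 2,4-dimethoxy-6-pentylbenzoyl chloride | CCCCCc1cc(OC)cc(OC)c1C(=O)Cl | intermediate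
8 | 3-hydroxy-5-pentylphenyl 2,4-dimethoxy-6-pentylbenzoate | CCCCCc1cc(O)cc(OC(=O)c2c(CCCCC)cc(OC)cc2OC)c1 | intermediate
9 | formaldehyde (used as paraformaldehyde) | C=O | starting material
10 | 3-hydroxy-4-(hydroxymethyl)-5-pentylphenyl 2,4-dimethoxy-6-pentylbenzoate (salicyl alcohol, present as its magnesium salt in the flask in step 6; drawn neutral) | CCCCCc1cc(OC(=O)c2c(CCCCC)cc(OC)cc2OC)cc(O)c1CO | intermediate
11 | 4-formyl-3-hydroxy-5-pentylphenyl 2,4-dimethoxy-6-pentylbenzoate | CCCCCc1cc(OC(=O)c2c(CCCCC)cc(OC)cc2OC)cc(O)c1C=O | intermediate
12 | 4-[(2,4-dimethoxy-6-pentylbenzoyl)oxy]-2-hydroxy-6-pentylbenzoic acid | CCCCCc1cc(OC(=O)c2c(CCCCC)cc(OC)cc2OC)cc(O)c1C(=O)O | target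

## Step count and risks

Total step count: 7. Longest linear sequence: 7 steps (1 to 2 to 5 to 6 to 7 to 8 to 11 to 12), with olivetol 1 entering a second time in step 5.

**Step 6 (key step).** The most likely failure is formylation at the other ortho carbon, between the hydroxyl and the ester oxygen, because the preference between the two flanked ortho sites has not been tested on this monoester. A second risk is acyl transfer or cleavage of the depside ester by the magnesium methoxide formed during the hydride transfer. The fallback reverses the order of C–C and C–O bond formation. It sets out from olivetol 1, which is formylated under Vilsmeier–Haack conditions (POCl3, DMF) to 2,4-dihydroxy-6-pentylbenzaldehyde F1. The C2 hydroxyl of F1 is tied up in a hydrogen bond to the aldehyde, so acid chloride 7 with Et3N in CH2Cl2 should acylate the C4 hydroxyl. This comes back to the route at 11.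

**Step 7.** Electrophilic chlorination of either electron-rich ring may outrun the scavenger, the free phenol may be oxidised by chlorine dioxide, or the hydrogen-bonded aldehyde may react slowly. Warming to force conversion would bring on decarboxylation. The fallback masks the phenol. It sets out from 11, which is benzylated (benzyl bromide, K2CO3, DMF) to 3-(benzyloxy)-4-formyl-5-pentylphenyl 2,4-dimethoxy-6-pentylbenzoate F2. The same chlorite oxidation on this non-phenolic aldehyde gives 2-(benzyloxy)-4-[(2,4-dimethoxy-6-pentylbenzoyl)oxy]-6-pentylbenzoic acid F3. Hydrogenolysis (H2, Pd/C, ethyl acetate) comes back to the route at 12.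

**Step 5.** Over-acylation to the bis-ester may occur, and acylation by the doubly ortho-substituted acid chloride may be slow enough for hydrolysis to compete. The fallback uses a partner with only one free hydroxyl and a stronger nucleophile. It sets out from 1, which is mono-benzylated (benzyl bromide, one equivalent, K2CO3, acetone) to 3-(benzyloxy)-5-pentylphenol F4. The sodium phenoxide of F4 (NaH, THF) is acylated by 7 to 3-(benzyloxy)-5-pentylphenyl 2,4-dimethoxy-6-pentylbenzoate F5. Hydrogenolysis (H2, Pd/C, ethyl acetate) comes back to the route at 8.

**Step 2.** Competing attack at the carbon between the two methoxy groups would give an isomeric aldehyde that is hard to separate, and the isomer would then be carried into step 3. The fallback changes the electrophile and bypasses the chlorite oxidation. It sets out from 2, which is brominated with N-bromosuccinimide in acetonitrile to 2-bromo-1,5-dimethoxy-3-pentylbenzene F6. Halogen–lithium exchange (n-BuLi, THF, −78 °C) and quenching with CO2 comes back to the route at 6.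

## Further compounds

F1 | step 6 | 2,4-dihydroxy-6-pentylbenzaldehyde | CCCCCc1cc(O)cc(O)c1C=O
F2 | step 7 | 3-(benzyloxy)-4-formyl-5-pentylphenyl 2,4-dimethoxy-6-pentylbenzoate | CCCCCc1cc(OC(=O)c2c(CCCCC)cc(OC)cc2OC)cc(OCc2ccccc2)c1C=O
F3 | step 7 | 2-(benzyloxy)-4-[(2,4-dimethoxy-6-pentylbenzoyl)oxy]-6-pentylbenzoic acid | CCCCCc1cc(OC(=O)c2c(CCCCC)cc(OC)cc2OC)cc(OCc2ccccc2)c1C(=O)O
F4 | step 5 | 3-(benzyloxy)-5-pentylphenol | CCCCCc1cc(O)cc(OCc2ccccc2)c1
F5 | step 5 | 3-(benzyloxy)-5-pentylphenyl 2,4-dimethoxy-6-pentylbenzoate | CCCCCc1cc(OCc2ccccc2)cc(OC(=O)c2c(CCCCC)cc(OC)cc2OC)c1
F6 | step 2 | 2-bromo-1,5-dimethoxy-3-pentylbenzene | CCCCCc1cc(OC)cc(OC)c1Br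
A1 | alternative 1 | benzyl 2-hydroxy-4-oxo-6-pentylcyclohex-2-ene-1-carboxylate (racemic, trans) | CCCCC[C@@H]1CC(=O)C=C(O)[C@H]1C(=O)OCc1ccccc1
A2 | alternative 1 | dibenzyl malonate | O=C(CC(=O)OCc1ccccc1)OCc1ccccc1
A3 | alternative 1 | (E)-non-3-en-2-one | CCCCC/C=C/C(C)=O
A4 | alternative 1 | benzyl 4-[(2,4-dimethoxy-6-pentylbenzoyl)oxy]-2-hydroxy-6-pentylbenzoate | CCCCCc1cc(OC(=O)c2c(CCCCC)cc(OC)cc2OC)cc(O)c1C(=O)OCc1ccccc1
A5 | alternative 2 | benzyl 2-(benzyloxy)-4-[(2,4-dimethoxy-6-pentylbenzoyl)oxy]-6-pentylbenzoate | CCCCCc1cc(OC(=O)c2c(CCCCC)cc(OC)cc2OC)cc(OCc2ccccc2)c1C(=O)OCc1ccccc1
A6 | alternative 2 | Brassard diene, 1,3-dimethoxy-1-(trimethylsilyloxy)buta-1,3-diene | C=C(OC)C=C(OC)O[Si](C)(C)C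
A7 | alternative 2 | benzyl 2-(benzyloxy)-4-(oct-2-ynoyloxy)-6-pentylbenzoate | CCCCCC#CC(=O)Oc1cc(CCCCC)c(C(=O)OCc2ccccc2)c(OCc2ccccc2)c1
A8 | alternative 2 | benzyl 2-(benzyloxy)-4-hydroxy-6-pentylbenzoate | CCCCCc1cc(O)cc(OCc2ccccc2)c1C(=O)OCc1ccccc1
A9 | alternative 3 | benzyl 2-(benzyloxy)-4-[(2,4-dihydroxy-6-pentylbenzoyl)oxy]-6-pentylbenzoate | CCCCCc1cc(OC(=O)c2c(CCCCC)cc(O)cc2O)cc(OCc2ccccc2)c1C(=O)OCc1ccccc1
A10 | alternative 3 | 6-(2,4-dioxononyl)-2,2-dimethyl-4H-1,3-dioxin-4-one | CCCCCC(=O)CC(=O)CC1=CC(=O)OC(C)(C)O1
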